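The synthesis opens ring C (the cyclohexene) at its alkene. Neither alkene carbon is stereogenic: one bears CH2O and is bonded to the spiro centre, the other is the CH next to the secondary allylic carbinol. Every other ring C bond ends at a stereocentre. Ring-closing metathesis makes this C=C, and so ring C and the spiro junction, in one operation, expelling only ethylene. The precursor 29 is the intact cis-fused lactone/cyclopentane bicycle (rings A and B). Its quaternary C7 bears a 1-(PMB-oxymethyl)vinyl group endo and the chain CH(CH3)–CH(OTBS)–CH(OTBS)–CH=CH2 exo, so all six stereocentres precede closure. The lactone methylene and the angelate follow.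

Key step: step 16

Remark (conventions and one assumption):
- Positions follow 2-oxabicyclo[3.3.0]octane numbering: C1 = O–CH, O2, C3 = C=O, C4, C5 = ring-fusion CH, C6, C7, C8.
- C1′–C5′ is the chain CH(CH3)–CH(O)–CH(O)–CH=CH2 on C7.
- exo = convex face (side of H1/H5); endo = concave face.
- PMB = 4-methoxybenzyl; TBS = tert-butyldimethylsilyl.
- It is assumed that water opens the exo bromonium ion of 1 at C7, the alkene carbon remote from the ring fusion.

Step 1
Reactants: 1 (1R,5S)-2-oxabicyclo[3.3.0]oct-6-en-3-one
Product: 2 6-exo-bromo-7-endo-hydroxy-2-oxabicyclo[3.3.0]octan-3-one (ring fusion as in 1)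
Conditions: NBS, acetone–H2O, 0 °C to rt
Reagents that add atoms: N-bromosuccinimide O=C1CCC(=O)N1Br; water O
Why: Bromohydrin formation: the bromonium ion forms on the open exo face and water opens it anti at C7, whose endo side is less screened than that of C6, so oxygen ends up at C7 (both new centres are erased in steps 2 and 3).

Step 2
Reactants: 2 bromohydrin
Product: 3 7-endo-hydroxy-2-oxabicyclo[3.3.0]octan-3-one
Conditions: Bu3SnH, AIBN (cat.), toluene, 80 °C
Reagents that add atoms: none
Why: Tin hydride radical-chain dehalogenation removes the secondary bromide under neutral conditions that leave carbinol and lactone alone and create no stereocentre.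

Step 3
Reactants: 3 hydroxy lactone
Product: 4 cis-2-oxabicyclo[3.3.0]octane-3,7-dione (keto lactone)
Conditions: Dess–Martin periodinane, CH2Cl2, rt
Reagents that add atoms: none
Why: Dess–Martin oxidation is base-free, which matters because 4 is a β-acyloxy ketone that would lose the lactone carboxylate by E1cB elimination under basic conditions.

Step 4
Reactants: 5 4-methoxybenzyl alcohol; 6 2,3-dibromopropene
Product: 8 2-bromoallyl 4-methoxybenzyl ether, via sodium alkoxide 7 (not isolated)
Conditions: NaH, THF, 0 °C; then 6, 0 °C to rt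
Reagents that add atoms: none
Why: Williamson ether synthesis: the alkoxide displaces the allylic bromide (SN2), whereas the vinylic C–Br bond is inert and is kept for step 5.

Step 5
Reactants: 8 2-bromoallyl PMB ether; 4 keto lactone
Product: 11 7-endo-hydroxy-7-exo-[1-(PMB-oxymethyl)vinyl] lactone (tertiary allylic alcohol), via alkenyllithium 9 (not isolated), via alkenylcerium dichloride 10 (not isolated)
Conditions: t-BuLi (2 equiv per 8), THF, −78 °C; anhydrous CeCl3, −78 °C; then 4, −78 °C; aq NH4Cl
Reagents that add atoms: none
Why: Bromine–lithium exchange and transmetalation give a weakly basic organocerium reagent whose 1,2-addition to the cyclopentanone at −78 °C outruns enolisation (hence β-elimination) and attack on the lactone; exo attack gives the endo carbinol, a centre that step 6 erases.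

Step 6
Reactants: 11 tertiary allylic alcohol
Product: 12 7-[1-hydroxy-3-(PMB-oxy)propan-2-ylidene] lactone (primary allylic alcohol; mixture of both alkene geometries)
Conditions: Ph3SiOReO3 (5 mol%), Et2O, 0 °C
Reagents that add atoms: none
Why: Rhenium-oxo-catalysed 1,3-transposition of an allylic alcohol ([3,3] shift of the perrhenate ester) runs towards the primary alcohol and the tetrasubstituted alkene; the alkene geometry cannot be controlled because C6H2 and C8H2 are nearly alike, and step 7 is designed not to need it.

Step 7
Reactants: 12 primary allylic alcohol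
Product: 14 7-exo-(2-oxoethyl)-7-endo-[1-(PMB-oxymethyl)vinyl] lactone (aldehyde), via vinyl ether 13 (not isolated)
Conditions: Pd(OCOCF3)2 (5 mol%), 4,7-diphenyl-1,10-phenanthroline, Et3N (cat.), n-butyl vinyl ether, 75 °C; evaporate; xylenes, 140 °C
Reagents that add atoms: n-butyl vinyl ether C=COCCCC
Why: Transvinylation followed by an aliphatic Claisen rearrangement ([3,3], suprafacial): the new C7–C bond forms on the exo face because the folded lactone ring screens the endo face, which sets the quaternary centre, and since the migrating terminus is an unsubstituted CH2 both alkene isomers of 12 converge on one product.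

Step 8
Reactants: 14 aldehyde
Product: 15 the corresponding 7-exo-acetic acid
Conditions: NaClO2, NaH2PO4, 2-methyl-2-butene, t-BuOH–H2O, rt
Reagents that add atoms: sodium chlorite [Na+].[O-]Cl=O
Why: Pinnick oxidation converts the aldehyde selectively, the alkene scavenger protecting the 1,1-disubstituted alkene and the PMB ring from hypochlorous acid.

Step 9
Reactants: 15 acid; 16 (R)-4-benzyl-2-oxazolidinone
Product: 18 N-acyl oxazolidinone (imide), via mixed pivalic anhydride 17 (not isolated)
Conditions: PivCl, Et3N, THF, −20 °C; then LiCl, 16, −20 °C to rt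
Reagents that add atoms: none
Why: Mixed-anhydride N-acylation under LiCl/Et3N conditions attaches the Evans auxiliary without strong base, attack occurring at the less hindered CH2–C=O carbonyl of 17.

Step 10
Reactants: 18 imide
Product: 20 (1′R)-α-methyl imide, via Z sodium enolate 19 (not isolated)
Conditions: NaHMDS (1.05 equiv), THF, −78 °C; MeI, −78 to −40 °C
Reagents that add atoms: iodomethane CI
Why: Evans asymmetric alkylation: the chelated Z enolate is shielded on one face by the benzyl group, so MeI enters from the other and sets C1′ as R, an external control element being required because the ring offers none (step 6); the imide is the most acidic C–H acid present and the amide/amine pair lets any lactone enolate revert.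

Step 11
Reactants: 20 α-methyl imide
Product: 21 triol (C1–OH, C5–CH2CH2OH, C1′–CH2OH)
Conditions: LiBH4, H2O (1 equiv per LiBH4), Et2O, 0 °C to rt
Reagents that add atoms: none
Why: Borohydride reduction attacks the exocyclic imide carbonyl and releases the auxiliary; the lactone is knowingly reduced as well because step 12 restores it, and C1′ is not enolised under these conditions.

Step 12
Reactants: 21 triol
Product: 24 (1′R)-α-methyl aldehyde on the re-formed cis-fused lactone, via lactol 22 (not isolated), via hydroxy lactone 23 (not isolated)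
Conditions: TEMPO (20 mol%), PhI(OAc)2 (3.5 equiv), CH2Cl2, rt
Reagents that add atoms: none
Why: TEMPO/PhI(OAc)2 oxidation takes only primary alcohols: the unhindered one gives an aldehyde that closes with the C1 hydroxyl to the lactol and is oxidised on to the lactone (oxidative lactonisation of a 1,4-diol), and the hindered one stops at the aldehyde without epimerising C1′.

Step 13
Reactants: 25 allyl tert-butyldimethylsilyl ether
Product: 27 (Z)-tributyl[3-(TBS-oxy)allyl]stannane, via allyllithium 26 (not isolated)
Conditions: s-BuLi, THF–HMPA, −78 °C; Bu3SnCl, −78 °C to rt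
Reagents that add atoms: tributyltin chloride CCCC[Sn](Cl)(CCCC)CCCC
Why: Deprotonation of the allyl silyl ether gives the oxygen-chelated Z allyllithium, which the tin chloride traps at the γ-carbon, the regiochemistry known for this reagent class.

Step 14
Reactants: 24 α-methyl aldehyde; 27 γ-silyloxyallylstannane
Product: 28 (1′R,2′S,3′S)-2′-hydroxy-3′-(TBS-oxy) homoallylic alcohol
Conditions: BF3·OEt2, CH2Cl2, −78 °C (Lewis acid added last); aq NaHCO3
Reagents that add atoms: none
Why: Lewis-acid-promoted γ-silyloxyallylstannane addition (SE2′, open antiperiplanar transition state) gives the syn C2′/C3′ diol relationship, and Felkin–Anh attack anti to the very large quaternary C7 substituent sets C2′ as S (hence C3′ as S) relative to C1′.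

Step 15
Reactants: 28 homoallylic alcohol
Product: 29 bis-TBS diene (metathesis precursor)
Conditions: TBSOTf, 2,6-lutidine, CH2Cl2, 0 °C to rt
Reagents that add atoms: tert-butyldimethylsilyl triflate CC(C)(C)[Si](C)(C)OS(=O)(=O)C(F)(F)F
Why: Silyl triflate silylation is strong enough for the hindered C2′ hydroxyl and gives two identical groups that fall together in the last step.

Step 16
Reactants: 29 bis-TBS diene
Product: 30 protected spiro cyclohexene lactone
Conditions: second-generation Hoveyda–Grubbs catalyst (H2IMes)Cl2Ru(=CH-C6H4-2-OiPr) (10 mol%), 1,4-benzoquinone (20 mol%), toluene (2 mM), 80 °C, argon sparge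
Reagents that add atoms: none
Why: Ring-closing olefin metathesis (Chauvin mechanism): the catalyst trades its benzylidene for the unhindered C4′=C5′ vinyl group, the new alkylidene adds across the neighbouring 1,1-disubstituted alkene to a ruthenacyclobutane, and cycloreversion releases 30 and Ru=CH2, ethylene being the only by-product. The closest known reaction type is the metathesis closure of a monosubstituted onto a 1,1-disubstituted alkene that gives a trisubstituted cyclohexene beside a quaternary carbon. Ring C closes as a six-membered carbocycle by intramolecular [2+2] cycloaddition/cycloreversion, and because both partners hang from C7 the same event completes the spiro junction. No stereocentre is made or touched, and the alkene geometry is dictated by the ring. The selectivity needed is closure rather than dimerisation through the vinyl termini or alkene migration; it is secured by high dilution, by the geminal attachment of both arms to C7 (Thorpe–Ingold effect), by the syn bis(silyloxy) unit whose bulky groups prefer to be anti and thereby hold C1′ and the vinyl group gauche, and by the absence of any third reactive alkene, C4 of the lactone still being saturated. Benzoquinone intercepts ruthenium hydrides and the argon stream removes ethylene.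

Step 17
Reactants: 30 spiro cyclohexene lactone
Product: 34 α-methylene lactone (PMB and both TBS groups retained), via lithium enolate 31 (not isolated), via Mannich base 32 (not isolated), via ammonium iodide 33 (not isolated)
Conditions: LDA, THF, −78 °C; Me2N=CH2 I (Eschenmoser's salt), −78 °C to rt; crude amine: MeI, THF, rt; aq NaHCO3/CH2Cl2, rt
Reagents that add atoms: Eschenmoser's salt C=[N+](C)C.[I-]
Why: α-Methylenation by Mannich reaction of the lactone enolate, quaternisation and Hofmann-type β-elimination; C4 is the only enolisable position and becomes sp2, so the face of aminomethylation is irrelevant.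

Step 18
Reactants: 34 α-methylene lactone
Product: 35 primary allylic alcohol
Conditions: DDQ, CH2Cl2–pH 7 buffer, 0 °C
Reagents that add atoms: none
Why: Oxidative PMB cleavage (hydride abstraction by DDQ, hydrolysis of the oxocarbenium ion) is orthogonal to the silyl ethers and to the electron-poor methylene lactone.

Step 19
Reactants: 35 primary allylic alcohol; 36 angelic acid
Product: 38 angelate bis-TBS ether, via mixed anhydride 37 (not isolated)
Conditions: 36, 2,4,6-trichlorobenzoyl chloride, Et3N, toluene, rt; filter; 35, toluene, 80 °C (no DMAP)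
Reagents that add atoms: none
Why: Yamaguchi-type mixed-anhydride esterification run without a nucleophilic catalyst, because reversible conjugate addition of such bases is what turns angelates (Z) into tiglates (E); the primary alcohol attacks the less hindered angeloyl carbonyl.

Step 20
Reactants: 38 angelate bis-TBS ether
Product: 39 CNP0224912.1 (target)
Conditions: HF·pyridine, pyridine, THF, 0 °C to rt
Reagents that add atoms: none
Why: Acidic fluoride desilylation removes both TBS groups while avoiding basic conditions that would add to the methylene lactone or isomerise the angelate; no stereocentre is affected.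

Compound list
1 | (1R,5S)-2-oxabicyclo[3.3.0]oct-6-en-3-one | O=C1C[C@H]2C=CC[C@H]2O1 | starting material
2 | 6-exo-bromo-7-endo-hydroxy lactone | C1C(=O)O[C@@H]2C[C@H](O)[C@@H](Br)[C@H]12 | intermediate
3 | 7-endo-hydroxy lactone | C1C(=O)O[C@@H]2C[C@H](O)C[C@H]12 | intermediate
4 | cis-2-oxabicyclo[3.3.0]octane-3,7-dione | C1C(=O)O[C@@H]2CC(=O)C[C@H]12 | intermediate
5 | 4-methoxybenzyl alcohol | COc1ccc(CO)cc1 | starting material
6 | 2,3-dibromopropene | C=C(Br)CBr | starting material
7 | sodium 4-methoxybenzyl oxide | COc1ccc(C[O-])cc1.[Na+] | intermediate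
8 | 2-bromoallyl 4-methoxybenzyl ether | C=C(Br)COCc1ccc(OC)cc1 | intermediate
9 | 1-(PMB-oxymethyl)vinyllithium | [Li]C(=C)COCc1ccc(OC)cc1 | intermediate
10 | 1-(PMB-oxymethyl)vinylcerium dichloride | Cl[Ce](Cl)C(=C)COCc1ccc(OC)cc1 | intermediate
11 | tertiary allylic alcohol (OH endo, alkenyl exo) | C1C(=O)O[C@@H]2C[C@@](O)(C(=C)COCc3ccc(OC)cc3)C[C@H]12 | intermediate
12 | exocyclic primary allylic alcohol (both alkene geometries) | C1C(=O)O[C@@H]2CC(=C(CO)COCc3ccc(OC)cc3)C[C@H]12 | intermediate
13 | vinyl ether of 12 | C1C(=O)O[C@@H]2CC(=C(COC=C)COCc3ccc(OC)cc3)C[C@H]12 | intermediate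
14 | quaternary aldehyde (CH2CHO exo, alkenyl endo) | C1C(=O)O[C@@H]2C[C@@](C[C@H]12)(C(=C)COCc3ccc(OC)cc3)CC=O | intermediate
15 | quaternary acetic acid | C1C(=O)O[C@@H]2C[C@@](C[C@H]12)(C(=C)COCc3ccc(OC)cc3)CC(=O)O | intermediate
16 | (R)-4-benzyl-2-oxazolidinone | O=C1N[C@H](Cc2ccccc2)CO1 | starting material
17 | mixed pivalic anhydride of 15 | C1C(=O)O[C@@H]2C[C@@](C[C@H]12)(C(=C)COCc3ccc(OC)cc3)CC(=O)OC(=O)C(C)(C)C | intermediate
18 | N-acyl oxazolidinone | C1C(=O)O[C@@H]2C[C@@](C[C@H]12)(C(=C)COCc3ccc(OC)cc3)CC(=O)N4[C@H](Cc5ccccc5)COC4=O | intermediate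
19 | Z sodium enolate of 18 | C1C(=O)O[C@@H]2C[C@@](C[C@H]12)(C(=C)COCc3ccc(OC)cc3)/C=C(\[O-])N4[C@H](Cc5ccccc5)COC4=O.[Na+] | intermediate
20 | (1′R)-α-methyl imide | C1C(=O)O[C@@H]2C[C@@](C[C@H]12)(C(=C)COCc3ccc(OC)cc3)[C@@H](C)C(=O)N4[C@H](Cc5ccccc5)COC4=O | intermediate
21 | triol | OCC[C@H]1C[C@](C(=C)COCc2ccc(OC)cc2)([C@@H](C)CO)C[C@H]1O | intermediate
22 | lactol (anomeric centre undefined) | C1C(O)O[C@@H]2C[C@@](C[C@H]12)(C(=C)COCc3ccc(OC)cc3)[C@@H](C)CO | intermediate
23 | hydroxy lactone | C1C(=O)O[C@@H]2C[C@@](C[C@H]12)(C(=C)COCc3ccc(OC)cc3)[C@@H](C)CO | intermediate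
24 | (1′R)-α-methyl aldehyde | C1C(=O)O[C@@H]2C[C@@](C[C@H]12)(C(=C)COCc3ccc(OC)cc3)[C@@H](C)C=O | intermediate
25 | allyl tert-butyldimethylsilyl ether | C=CCO[Si](C)(C)C(C)(C)C | starting material
26 | (Z)-3-(TBS-oxy)allyllithium | [Li]C/C=C\O[Si](C)(C)C(C)(C)C | intermediate
27 | (Z)-tributyl[3-(TBS-oxy)allyl]stannane | CCCC[Sn](CCCC)(CCCC)C/C=C\O[Si](C)(C)C(C)(C)C | intermediate
28 | (1′R,2′S,3′S) homoallylic alcohol | C1C(=O)O[C@@H]2C[C@@](C[C@H]12)(C(=C)COCc3ccc(OC)cc3)[C@@H](C)[C@H](O)[C@@H](O[Si](C)(C)C(C)(C)C)C=C | intermediate
29 | bis-TBS diene (metathesis precursor) | C1C(=O)O[C@@H]2C[C@@](C[C@H]12)(C(=C)COCc3ccc(OC)cc3)[C@@H](C)[C@H](O[Si](C)(C)C(C)(C)C)[C@@H](O[Si](C)(C)C(C)(C)C)C=C | intermediate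
30 | protected spiro cyclohexene lactone | C1C(=O)O[C@@H]2C[C@@]3(C[C@H]12)C(COCc4ccc(OC)cc4)=C[C@H](O[Si](C)(C)C(C)(C)C)[C@@H](O[Si](C)(C)C(C)(C)C)[C@@H]3C | intermediate
31 | lithium enolate of 30 | C1=C([O-])O[C@@H]2C[C@@]3(C[C@H]12)C(COCc4ccc(OC)cc4)=C[C@H](O[Si](C)(C)C(C)(C)C)[C@@H](O[Si](C)(C)C(C)(C)C)[C@@H]3C.[Li+] | intermediate
32 | 4-exo-(dimethylaminomethyl) lactone (Mannich base) | CN(C)C[C@H]1C(=O)O[C@@H]2C[C@@]3(C[C@H]12)C(COCc4ccc(OC)cc4)=C[C@H](O[Si](C)(C)C(C)(C)C)[C@@H](O[Si](C)(C)C(C)(C)C)[C@@H]3C | intermediate
33 | trimethylammonium iodide of 32 | C[N+](C)(C)C[C@H]1C(=O)O[C@@H]2C[C@@]3(C[C@H]12)C(COCc4ccc(OC)cc4)=C[C@H](O[Si](C)(C)C(C)(C)C)[C@@H](O[Si](C)(C)C(C)(C)C)[C@@H]3C.[I-] | intermediate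
34 | α-methylene lactone, PMB/bis-TBS protected | C=C1C(=O)O[C@@H]2C[C@@]3(C[C@H]12)C(COCc4ccc(OC)cc4)=C[C@H](O[Si](C)(C)C(C)(C)C)[C@@H](O[Si](C)(C)C(C)(C)C)[C@@H]3C | intermediate
35 | primary allylic alcohol | C=C1C(=O)O[C@@H]2C[C@@]3(C[C@H]12)C(CO)=C[C@H](O[Si](C)(C)C(C)(C)C)[C@@H](O[Si](C)(C)C(C)(C)C)[C@@H]3C | intermediate
36 | angelic acid, (Z)-2-methylbut-2-enoic acid | C/C=C(/C)C(=O)O | starting material
37 | angelic 2,4,6-trichlorobenzoic anhydride | C/C=C(/C)C(=O)OC(=O)c1c(Cl)cc(Cl)cc1Cl | intermediate
38 | angelate bis-TBS ether | C=C1C(=O)O[C@@H]2C[C@@]3(C[C@H]12)C(COC(=O)/C(C)=C\C)=C[C@H](O[Si](C)(C)C(C)(C)C)[C@@H](O[Si](C)(C)C(C)(C)C)[C@@H]3C | intermediate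
39 | CNP0224912.1 | C=C1C(=O)O[C@@H]2C[C@@]3(C[C@H]12)C(COC(=O)/C(C)=C\C)=C[C@H](O)[C@@H](O)[C@@H]3C | target

Total step count: 20. Longest linear sequence: 18 (steps 1–3, 5–12 and 14–20; steps 4 and 13 make reagents).

Steps most likely to fail

Step 16. The alkylidene loaded at the vinyl group may fail to engage the neopentyl-type 1,1-disubstituted alkene. Dimerisation through the vinyl termini or hydride-induced alkene migration would then take over.
- The fallback sets out from 29 and returns at 30.
- Both terminal alkenes are cleaved (OsO4 cat., NaIO4, 2,6-lutidine, dioxane–H2O) to the keto aldehyde F1, in which the two carbons to be joined are carbonyl carbons.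
- An intramolecular McMurry coupling (TiCl3(DME)1.5, Zn–Cu couple, DME, reflux, slow addition) then forms the same ring C double bond reductively.

Step 10. The lactone may be deprotonated in competition, leading to methylation at C4 or self-condensation. Alternatively the enolate, flanked by the quaternary carbon, may alkylate too slowly.
- The fallback sets out from 18 and returns at 20.
- Soft enolisation (TiCl4, i-Pr2NEt, CH2Cl2, 0 °C) touches only the chelating imide.
- Reaction of this titanium enolate with s-trioxane/TiCl4 brings in a CH2OH group from the face that MeI would use, giving the hydroxymethyl imide F2.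
- Iodination (I2, PPh3, imidazole) gives the primary iodide F3.
- Radical reduction (Bu3SnH, AIBN, toluene, 80 °C) turns CH2I into the methyl group of 20.

Step 14. Facial discrimination at the aldehyde may be insufficient, or the neighbouring 1,1-disubstituted alkene may attack the Lewis-acid-activated aldehyde in a Prins-type closure.
- The fallback sets out from 24 and returns at 29.
- It uses a reagent-controlled γ-alkoxyallylboration through a closed chair transition state, with no Lewis acid present when the aldehyde is added.
- The reagent is made from allyl methoxymethyl ether (s-BuLi, THF, −78 °C; (+)-B-methoxydiisopinocampheylborane from (−)-α-pinene; BF3·OEt2). Aldehyde 24 is then added at −78 °C, followed by ethanolamine work-up.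
- This reinforces the Felkin–Anh preference and gives the syn 3′-MOM ether alcohol F4.
- Acidic methanolysis (cat. HCl, MeOH, 40 °C) gives the syn diol F5.
- Double silylation (TBSOTf, 2,6-lutidine) gives 29.

Further compounds
F1 | step 16 | keto aldehyde from cleavage of both alkenes of 29 | C1C(=O)O[C@@H]2C[C@@](C[C@H]12)(C(=O)COCc3ccc(OC)cc3)[C@@H](C)[C@H](O[Si](C)(C)C(C)(C)C)[C@@H](O[Si](C)(C)C(C)(C)C)C=O
F2 | step 10 | α-hydroxymethyl imide | C1C(=O)O[C@@H]2C[C@@](C[C@H]12)(C(=C)COCc3ccc(OC)cc3)[C@@H](CO)C(=O)N4[C@H](Cc5ccccc5)COC4=O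
F3 | step 10 | α-iodomethyl imide | C1C(=O)O[C@@H]2C[C@@](C[C@H]12)(C(=C)COCc3ccc(OC)cc3)[C@@H](CI)C(=O)N4[C@H](Cc5ccccc5)COC4=O
F4 | step 14 | syn 2′-hydroxy-3′-(methoxymethoxy) homoallylic alcohol | C1C(=O)O[C@@H]2C[C@@](C[C@H]12)(C(=C)COCc3ccc(OC)cc3)[C@@H](C)[C@H](O)[C@@H](OCOC)C=C
F5 | step 14 | syn 2′,3′-diol | C1C(=O)O[C@@H]2C[C@@](C[C@H]12)(C(=C)COCc3ccc(OC)cc3)[C@@H](C)[C@H](O)[C@@H](O)C=C
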